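Assumption: the target has no stereocentre and no stereogenic double bond, so the structure as drawn is its only stereoisomer and no enantiocontrol is needed.

**Retrosynthetic overview**
1. The target is opened at the pyranone O1–C2 bond, with a shift of two hydrogens, to its open-chain isomer, a 2'-hydroxyaryl (2E,4E)-dienone (redox-neutral cycloisomerization, C–O bond formation, last step).
2. The dienone is cut at its α,β C=C bond into 2'-hydroxy-4',5'-dimethoxyacetophenone and (E)-3-hydroxy-4-methoxycinnamaldehyde (Claisen–Schmidt).
3. The cinnamaldehyde is cut at its C=C bond into isovanillin and acetaldehyde (crossed aldol).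
4. Ring order: both benzene rings are bought; the 4-pyranone ring (ring C) is the only ring made and is closed last.

**Route**

Step 1
Reactants: 1 isovanillin (3-hydroxy-4-methoxybenzaldehyde); 2 acetaldehyde
Product: 4 (E)-3-(3-hydroxy-4-methoxyphenyl)prop-2-enal, via β-hydroxy aldehyde 3 (not isolated)
Conditions: NaOH (3 equiv), H2O/MeOH, −10 to 0 °C, 2 (1.8 equiv) added over 24 h; then aq HCl to pH 3
Reagents that add atoms: none
Why: Crossed aldol condensation in which non-enolisable 1, held as its phenoxide, meets slowly dosed acetaldehyde enolate, adduct 3 loses water by E1cB to the conjugated E-enal (thermodynamic geometry, not carried into the target), and the low acetaldehyde concentration limits self-condensation and a second homologation.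

Step 2
Reactants: 4 (E)-3-(3-hydroxy-4-methoxyphenyl)prop-2-enal; 5 1-(2-hydroxy-4,5-dimethoxyphenyl)ethanone (2'-hydroxy-4',5'-dimethoxyacetophenone)
Product: 7 (2E,4E)-1-(2-hydroxy-4,5-dimethoxyphenyl)-5-(3-hydroxy-4-methoxyphenyl)penta-2,4-dien-1-one, via β-hydroxy ketone 6 (not isolated)
Conditions: KOH (50% aq, 6 equiv), EtOH, N2, 0 °C to rt, 36 h; then ice/aq HCl
Reagents that add atoms: none
Why: Claisen–Schmidt condensation in which the methyl ketone enolate of 5 adds to aldehyde 4 (which has no enolisable hydrogen), E1cB dehydration of 6 gives the fully conjugated E,E-dienone, and the bis-phenoxide stays open-chain until it precipitates on acidification; no stereocentre is formed that is kept.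

Step 3
Reactants: 7 (2E,4E)-1-(2-hydroxy-4,5-dimethoxyphenyl)-5-(3-hydroxy-4-methoxyphenyl)penta-2,4-dien-1-one
Product: 10 2-[2-(3-hydroxy-4-methoxyphenyl)ethyl]-6,7-dimethoxy-4H-chromen-4-one, via 2-styrylchromanone 8 (not isolated), via exocyclic enol ether 9 (not isolated)
Conditions: RuHCl(CO)(PPh3)3 (5 mol%), DBU (20 mol%), anhydrous degassed 1,4-dioxane (0.1 M), 100 °C, Ar, 16 h
Reagents that add atoms: none
Why: Proposed new method: a redox-neutral cycloisomerization in which DBU generates the 2'-phenoxide that closes the O1–C2 bond by reversible 6-endo-trig oxa-Michael addition to give racemic chromanone 8, whose C2–H is allylic and α-oxygenated, so that reversible insertion of the styryl C=C into the divalent ruthenium hydride followed by β-hydride elimination toward C2 (a net 1,3-hydrogen shift) gives enol ether 9, which the base tautomerizes into the 4-pyranone, the thermodynamic sink that drains the dienone/chromanone equilibrium (estimated several kcal/mol downhill, since the vinylogous-ester chromone outweighs the lost styrene conjugation); the closest known reaction types are Ru–H isomerization of allyl and cinnamyl ethers to enol ethers, redox isomerization of allylic alcohols, and cycloisomerization of 2'-hydroxyaryl ynones to chromones, none of which has been shown to turn a 2'-hydroxy dienone into a 2-(2-arylethyl)chromone; the C2 stereocentre of 8 is destroyed, and the free phenols, methyl ethers and the product C2=C3 bond are inert because no hydrogen donor is present.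

**Compound list**
1 | isovanillin (3-hydroxy-4-methoxybenzaldehyde) | COc1ccc(C=O)cc1O | starting material
2 | acetaldehyde | CC=O | starting material
3 | 3-hydroxy-3-(3-hydroxy-4-methoxyphenyl)propanal (racemic aldol adduct) | COc1ccc(C(O)CC=O)cc1O | intermediate
4 | (E)-3-(3-hydroxy-4-methoxyphenyl)prop-2-enal | COc1ccc(/C=C/C=O)cc1O | intermediate
5 | 1-(2-hydroxy-4,5-dimethoxyphenyl)ethanone | CC(=O)c1cc(OC)c(OC)cc1O | starting material
6 | (E)-3-hydroxy-1-(2-hydroxy-4,5-dimethoxyphenyl)-5-(3-hydroxy-4-methoxyphenyl)pent-4-en-1-one (racemic aldol adduct) | COc1ccc(/C=C/C(O)CC(=O)c2cc(OC)c(OC)cc2O)cc1O | intermediate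
7 | (2E,4E)-1-(2-hydroxy-4,5-dimethoxyphenyl)-5-(3-hydroxy-4-methoxyphenyl)penta-2,4-dien-1-one | COc1ccc(/C=C/C=C/C(=O)c2cc(OC)c(OC)cc2O)cc1O | intermediate
8 | (E)-2-[2-(3-hydroxy-4-methoxyphenyl)ethenyl]-6,7-dimethoxy-2,3-dihydro-4H-chromen-4-one (racemic) | COc1ccc(/C=C/C2CC(=O)c3cc(OC)c(OC)cc3O2)cc1O | intermediate
9 | 2-[2-(3-hydroxy-4-methoxyphenyl)ethylidene]-6,7-dimethoxy-2,3-dihydro-4H-chromen-4-one (E/Z mixture, geometry not defined) | COc1ccc(CC=C2CC(=O)c3cc(OC)c(OC)cc3O2)cc1O | intermediate
10 | 2-[2-(3-hydroxy-4-methoxyphenyl)ethyl]-6,7-dimethoxy-4H-chromen-4-one (achiral) | COc1ccc(CCc2cc(=O)c3cc(OC)c(OC)cc3o2)cc1O | target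

**Totals**
Total steps: 3. Longest linear sequence: 3 steps (1 → 4 → 7 → 10); 5 enters at step 2.

**Steps most likely to fail, with fallbacks**

Step 3 (the proposed new cycloisomerization) is the riskiest. The ruthenium hydride may insert too slowly into the internal styryl ether of 8. It may shuttle hydrogen between molecules and give styrylchromone plus over-reduced material. It may also be tied up by the chelating 2'-hydroxy ketone of 7. The fallback uses known chemistry, sets out from 7 and comes back to the route at 10. Heating 7 with I2 (10 mol%) in DMSO at 130 °C for 1–2 h brings about the established oxidative cyclization of 2'-hydroxycinnamylideneacetophenones and gives (E)-2-[2-(3-hydroxy-4-methoxyphenyl)ethenyl]-6,7-dimethoxy-4H-chromen-4-one F1. Hydrogenation of this compound over 10% Pd/C (H2, 1 atm, EtOAc, rt, stopped after one equivalent is taken up) saturates only the styryl C=C bond, because the chromone C2=C3 bond is a vinylogous ester, and delivers 10.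

Step 2 (Claisen–Schmidt condensation) is the next risk. Both partners are phenoxides, so the condensation may be sluggish. Retro-aldol cleavage of 4 in strong hydroxide would release isovanillin and lead to a chalcone impurity. The fallback sets out from 5 (with 4) and comes back at 7. It replaces the one-pot thermodynamic condensation by a kinetic directed aldol addition and a separate dehydration. Ketone 5 is converted into its O,C-dilithio species with LiN(SiMe3)2 (2.1 equiv) in THF at −78 °C. The lithium phenoxide of 4, made separately with LiN(SiMe3)2 (1.0 equiv), is added at −78 °C. Quenching cold with aq NH4Cl allows β-hydroxy ketone 6 to be isolated; it is already in the compound list, so new compounds on this way: none F0. Adduct 6 is then dehydrated with p-TsOH (5 mol%) in toluene at 60 °C to give 7.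

Step 1 (crossed aldol with acetaldehyde) can suffer from acetaldehyde self-condensation, over-homologation to the dienal and incomplete conversion. The fallback sets out from 1 and comes back at 4. It replaces the aldol by a Wittig olefination: 1 is heated with Ph3P=CHCHO (1.1 equiv) in toluene at 80 °C. The stabilized ylide is E-selective, needs no base and tolerates the free phenol. New compounds on this way: none F0.

**Further compounds**
F0 | step 1 | none | none
F0 | step 2 | none | none
F1 | step 3 | (E)-2-[2-(3-hydroxy-4-methoxyphenyl)ethenyl]-6,7-dimethoxy-4H-chromen-4-one | COc1ccc(/C=C/c2cc(=O)c3cc(OC)c(OC)cc3o2)cc1O
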